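**Assumption:** Mururin C has no stereocentre or stereoaxis, so it is achiral and there is no enantiomer to control. The only stereo-features in the route are the E-alkene of chalcone 7 and one racemic sp3 centre in 8 and 9, which is erased when the furan aromatises.

## Retrosynthetic overview
1. The furan is the only ring formed, and it is closed last. The free ortho-phenol attacks the aryl ketone of an α-aryl-β-keto-aldehyde dimethyl acetal (TsOH/HFIP), and the acetal is unmasked as the C3-CHO.
2. The keto-acetal comes from an iodine(III)-mediated oxidative 1,2-aryl migration of a 2-benzyloxychalcone. This makes the C3–C3a bond by migration and turns the former salicylaldehyde carbon into the formyl carbon.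
3. The chalcone comes from a Claisen–Schmidt condensation of an O-benzyl 5-(3-hydroxypropyl)-o-vanillin with 3,4-bis(benzyloxy)-5-methoxyacetophenone.
4. The aldehyde comes from ortho-formylation of dihydroconiferyl alcohol. The ketone comes from mono-demethylation of acetosyringone.
5. Deliberately avoided: Sonogashira/heteroannulation of an o-iodophenol followed by Vilsmeier formylation, and biomimetic dihydrobenzofuran dehydrogenation.

## Forward route

**Step 1**
Reactants: 1, dihydroconiferyl alcohol [4-(3-hydroxypropyl)-2-methoxyphenol]
Product: 2, 2-hydroxy-5-(3-hydroxypropyl)-3-methoxybenzaldehyde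
Conditions: MgCl2 (3 equiv), Et3N (6 equiv), (CH2O)n (8 equiv), MeCN, reflux, 6 h; then 1 M HCl
Reagents that add atoms: paraformaldehyde/formaldehyde, C=O
Why: In this Casnati–Skattebøl ortho-formylation the magnesium phenoxide delivers CH2O to the only free ortho position, a second CH2O oxidises the salicyl alkoxide by hydride transfer, and any hemiformal on the aliphatic OH reverts in the acid work-up.

**Step 2**
Reactants: 2
Product: 3, 2-(benzyloxy)-5-(3-hydroxypropyl)-3-methoxybenzaldehyde
Conditions: BnBr (1.1 equiv), K2CO3, DMF, rt to 50 °C
Reagents that add atoms: benzyl bromide, BrCc1ccccc1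
Why: In this Williamson etherification K2CO3 ionises only the acidic salicylaldehyde phenol, so the primary alcohol stays free.

**Step 3**
Reactants: 4, acetosyringone [1-(4-hydroxy-3,5-dimethoxyphenyl)ethan-1-one]
Product: 5, 1-(3,4-dihydroxy-5-methoxyphenyl)ethan-1-one
Conditions: AlCl3 (1.2 equiv), pyridine (4.5 equiv), CH2Cl2, reflux, 24 h; then 2 M HCl
Reagents that add atoms: none
Why: In this chelation-directed Lewis-acid O-demethylation the aluminium phenoxide activates one neighbouring OMe for SN2 attack, and the five-membered Al-catecholate that forms consumes the single equivalent of Al, so the reaction stops at mono-cleavage.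

**Step 4**
Reactants: 5
Product: 6, 1-[3,4-bis(benzyloxy)-5-methoxyphenyl]ethan-1-one
Conditions: BnBr (2.4 equiv), K2CO3, DMF, 60 °C
Reagents that add atoms: benzyl bromide, BrCc1ccccc1
Why: This double Williamson etherification masks the oxidation-prone catechol with groups that resist the base of Step 5 and the acid and I(III) of Step 6, and K2CO3 is too weak to cause C-alkylation of the ketone.

**Step 5**
Reactants: 3 and 6
Product: 7, (E)-1-[3,4-bis(benzyloxy)-5-methoxyphenyl]-3-[2-(benzyloxy)-5-(3-hydroxypropyl)-3-methoxyphenyl]prop-2-en-1-one
Conditions: KOH (50% aq), EtOH/THF, rt, 36 h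
Reagents that add atoms: none
Why: In this Claisen–Schmidt condensation between a non-enolisable aldehyde and a methyl ketone, E1cB dehydration gives the thermodynamic E-enone, and the benzyl ethers and free alcohol are inert to the base.

**Step 6 (key step)**
Reactants: 7
Product: 8, (±)-1-[3,4-bis(benzyloxy)-5-methoxyphenyl]-2-[2-(benzyloxy)-5-(3-hydroxypropyl)-3-methoxyphenyl]-3,3-dimethoxypropan-1-one
Conditions: PhI(OH)OTs (1.2 equiv), MeOH/CH2Cl2 (3:1), rt, dark, 12 h; then aq NaHCO3
Reagents that add atoms: methanol (2 equiv), CO
Why: In this hypervalent-iodine oxidative 1,2-aryl migration of a chalcone, MeOH and I(III) add across the alkene (OMe at the benzylic carbon, I at the α-carbon), loss of PhI is assisted by the o-alkoxyaryl ring through a phenonium ion, and MeOH traps the resulting methoxycarbenium as the acetal, while primary alcohols and benzyl ethers are not oxidised by I(III) without a co-catalyst and the new stereocentre is racemic and later destroyed.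

**Step 7**
Reactants: 8
Product: 9, (±)-1-(3,4-dihydroxy-5-methoxyphenyl)-2-[2-hydroxy-5-(3-hydroxypropyl)-3-methoxyphenyl]-3,3-dimethoxypropan-1-one (partly present as cyclic hemiketal/cyclic acetal; used crude)
Conditions: H2 (1 atm), 10% Pd/C, EtOAc/MeOH (1:1), rt, 3 h; filter under Ar
Reagents that add atoms: none
Why: Neutral catalytic hydrogenolysis cleaves the three aryl benzyl ethers much faster than it reduces the hindered, electron-rich aryl ketone, no alkene is present at this stage, and any premature ring-chain tautomer feeds into the same product in Step 8.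

**Step 8**
Reactants: 9
Product: 10, mururin C [2-(3,4-dihydroxy-5-methoxyphenyl)-5-(3-hydroxypropyl)-7-methoxy-1-benzofuran-3-carbaldehyde]
Conditions: p-TsOH·H2O (1 equiv), (CF3)2CHOH (0.02 M), Ar, rt, 1–2 h; then pH 7 buffer
Reagents that add atoms: water (aldehyde oxygen on acetal hydrolysis), O
Why: In this acid-mediated cyclodehydration/acetal hydrolysis, strong acid in ionising, non-nucleophilic HFIP keeps phenol addition to the acetal carbon reversible, so the material drains through phenol addition to the ketone and E1 loss of water via a tertiary cation stabilised by the p-hydroxyaryl ring, giving the 2-aryl-3-formylbenzofuran rather than the 3-aroyl isomer.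

## Compound list
1 | dihydroconiferyl alcohol, 4-(3-hydroxypropyl)-2-methoxyphenol | COc1cc(CCCO)ccc1O | starting material
2 | 2-hydroxy-5-(3-hydroxypropyl)-3-methoxybenzaldehyde | COc1cc(CCCO)cc(C=O)c1O | intermediate
3 | 2-(benzyloxy)-5-(3-hydroxypropyl)-3-methoxybenzaldehyde | COc1cc(CCCO)cc(C=O)c1OCc2ccccc2 | intermediate
4 | acetosyringone | CC(=O)c1cc(OC)c(O)c(OC)c1 | starting material
5 | 1-(3,4-dihydroxy-5-methoxyphenyl)ethan-1-one | CC(=O)c1cc(O)c(O)c(OC)c1 | intermediate
6 | 1-[3,4-bis(benzyloxy)-5-methoxyphenyl]ethan-1-one | CC(=O)c1cc(OCc2ccccc2)c(OCc2ccccc2)c(OC)c1 | intermediate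
7 | (E)-tribenzyl chalcone | COc1cc(CCCO)cc(/C=C/C(=O)c2cc(OCc3ccccc3)c(OCc3ccccc3)c(OC)c2)c1OCc4ccccc4 | intermediate
8 | (±)-rearranged tribenzyl β-keto dimethyl acetal | COC(OC)C(C(=O)c1cc(OCc2ccccc2)c(OCc2ccccc2)c(OC)c1)c1cc(CCCO)cc(OC)c1OCc2ccccc2 | intermediate
9 | (±)-triphenolic β-keto dimethyl acetal | COC(OC)C(C(=O)c1cc(O)c(O)c(OC)c1)c1cc(CCCO)cc(OC)c1O | intermediate
10 | mururin C (achiral) | COc1cc(-c2oc3c(OC)cc(CCCO)cc3c2C=O)cc(O)c1O | target

## Summary
**Total steps:** 8.
**Longest linear sequence:** 6. Both branches are equal in length: Steps 1, 2, 5, 6, 7, 8 or Steps 3, 4, 5, 6, 7, 8.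

**Three steps most likely to fail**

1. **Step 6, aryl migration.**
   - Risk: the 2-OBn group is flanked on both sides and twisted out of conjugation, which lowers migratory aptitude. Competing pathways are α,β-dimethoxylation, participation by the OBn oxygen, and iodonium formation on the veratrole-type ring.
   - Fallback: reach the same oxidation level without a rearrangement. Brominate 1 ortho to the OH with NBS and benzylate it. Then carry out a Pd-catalysed α-arylation of ketone 6 to give the deoxybenzoin, and C-formylate with DMF-DMA. The resulting enaminone enters Steps 7 and 8.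

2. **Step 8, regiodivergent closure.**
   - Risk: irreversible loss of MeOH from the 2-methoxy-2,3-dihydrobenzofuran gives the 3-aroylbenzofuran isomer, and the catechol may degrade.
   - Fallback: remove the ambiguity by closing on a substrate with a single carbonyl. Cyclodehydrate the o-hydroxy deoxybenzoin to the 2-arylbenzofuran, with the ring-B benzyls retained and the side-chain OH protected as its acetate. Install C3-CHO by Vilsmeier–Haack formylation. Finish with BCl3/pentamethylbenzene debenzylation and mild methanolysis of the acetate.

3. **Step 1, formylation of a guaiacol that carries a free alcohol.**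
   - Risk: Mg chelation by the OMe group slows the reaction, and formaldehyde-derived by-products can form.
   - Fallback: build the side chain onto a ready-made aldehyde. O-Benzylate commercial 5-bromo-2-hydroxy-3-methoxybenzaldehyde. Then perform a B-alkyl Suzuki–Miyaura coupling with the 9-BBN adduct of allyl benzyl ether. The extra benzyl group is removed in the Step 7 hydrogenolysis.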